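**Retrosynthetic overview**
- Target 11 comes from 10 by BCl3 cleavage of the C8 isopropyl ether; the methyl ethers stay.
- 10 comes from flavone 8 by iridium-catalysed C–H borylation and oxidation on ring B. The strategy rests on one feature of 8: C5'–H (C3' of the target) is the only sp2 C–H with a single small ortho neighbour, the 4'-methoxy group. C3–H, C5–H and C2'–H are flanked on both sides, and C6'–H is ortho to ring C.
- 8 comes from chalcone 6 by iodine/DMSO oxidative cyclisation; 6 comes from acetophenone 4 and 3,4-dimethoxybenzaldehyde 5 by Claisen–Schmidt condensation.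
- 4 comes from 2',3'-dihydroxy-4'-methoxyacetophenone 1 by 3-O-isopropylation, C5 bromination and copper-catalysed methoxylation.
- Ring order: rings A and B are bought; ring C (the pyranone) is the only ring formed, in step 5.

Key step: step 6

Remark: compounds 1 and 5, and the 3-hydroxy-4,5-dimethoxybenzaldehyde used only in a fallback, are taken as catalogue compounds.

**Route**

Step 1
Reactants: 1 1-(2,3-dihydroxy-4-methoxyphenyl)ethan-1-one
Product: 2 1-(2-hydroxy-3-isopropoxy-4-methoxyphenyl)ethan-1-one
Conditions: 2-bromopropane (1.5 equiv), K2CO3 (1.2 equiv), DMF, 50 °C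
Reagents that add atoms: 2-bromopropane, CC(C)Br
Why: Williamson etherification; the 2-hydroxyl is held in a hydrogen bond to the acetyl carbonyl and its phenoxide is delocalised into the ketone, so the 3-hydroxyl should be alkylated, as in the usual conversion of gallacetophenone into its 2-hydroxy-3,4-dialkoxy ethers.

Step 2
Reactants: 2 1-(2-hydroxy-3-isopropoxy-4-methoxyphenyl)ethan-1-one
Product: 3 1-(5-bromo-2-hydroxy-3-isopropoxy-4-methoxyphenyl)ethan-1-one
Conditions: N-bromosuccinimide (1.05 equiv), MeCN, 0 °C to rt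
Reagents that add atoms: N-bromosuccinimide, O=C1CCC(=O)N1Br
Why: Electrophilic aromatic bromination; C5 is para to the free phenol, ortho to the 4-methoxy group and meta to the acetyl group, whereas C6 is ortho to the acetyl group and far less activated.

Step 3
Reactants: 3 1-(5-bromo-2-hydroxy-3-isopropoxy-4-methoxyphenyl)ethan-1-one
Product: 4 1-(2-hydroxy-3-isopropoxy-4,5-dimethoxyphenyl)ethan-1-one
Conditions: NaOMe (25% in MeOH, 5 equiv), CuBr (20 mol%), EtOAc (20 mol%), DMF, 110 °C; dilute HCl work-up
Reagents that add atoms: sodium methoxide, [Na+].[O-]C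
Why: Ullmann-type copper-catalysed methoxylation of an aryl bromide, the exchange used to turn 5-bromovanillin into syringaldehyde, which tolerates a free phenoxide and an aryl methyl ketone.

Step 4
Reactants: 4 1-(2-hydroxy-3-isopropoxy-4,5-dimethoxyphenyl)ethan-1-one; 5 3,4-dimethoxybenzaldehyde
Product: 6 (E)-3-(3,4-dimethoxyphenyl)-1-(2-hydroxy-3-isopropoxy-4,5-dimethoxyphenyl)prop-2-en-1-one
Conditions: KOH (50% aq.), EtOH, rt; dilute HCl work-up
Reagents that add atoms: none
Why: Claisen–Schmidt aldol condensation; the enolate of the methyl ketone adds to the non-enolisable aldehyde and E1cB loss of water should give the conjugated E-enone.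

Step 5
Reactants: 6 (E)-3-(3,4-dimethoxyphenyl)-1-(2-hydroxy-3-isopropoxy-4,5-dimethoxyphenyl)prop-2-en-1-one
Product: 8 2-(3,4-dimethoxyphenyl)-8-isopropoxy-6,7-dimethoxychromen-4-one, via flavanone 7 (not isolated)
Conditions: I2 (10 mol%), DMSO, 120 °C; aq. Na2S2O3 work-up
Reagents that add atoms: none
Why: Iodine-catalysed oxidative cyclisation of a 2'-hydroxychalcone; 6-endo oxa-Michael closure gives flavanone 7, which is iodinated at C3 and loses HI, and DMSO reoxidises the iodide so that little acid is present to threaten the isopropyl ether.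

Step 6
Reactants: 8 2-(3,4-dimethoxyphenyl)-8-isopropoxy-6,7-dimethoxychromen-4-one
Product: 10 2-(3-hydroxy-4,5-dimethoxyphenyl)-8-isopropoxy-6,7-dimethoxychromen-4-one, via aryl pinacol boronate 9 (not isolated)
Conditions: [Ir(OMe)(1,5-cyclooctadiene)]2 (5 mol%), 4,4'-di-tert-butyl-2,2'-bipyridine (10 mol%), B2pin2 (1.5 equiv), THF, 80 °C, sealed; then 30% aq. H2O2, 1 M aq. NaOH, THF, 0 °C, short contact; Na2S2O3, dilute HCl work-up
Reagents that add atoms: hydrogen peroxide, OO (oxygen of the new hydroxyl); bis(pinacolato)diboron, CC1(C)OB(OC1(C)C)B1OC(C)(C)C(C)(C)O1 (boron of intermediate 9 only)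
Why: The trivalent iridium tris(boryl) complex formed from the iridium methoxide dimer, the bipyridine and B2pin2 cleaves an aromatic C–H bond by oxidative addition, C–B reductive elimination gives boronate 9 and pinacolborane, and hydroperoxide then adds to boron and triggers a 1,2-aryl shift from boron to oxygen, so the new C–O bond stands exactly where the C–B bond was. The closest known reaction type is the sterically governed iridium-catalysed arene C–H borylation with one-pot oxidation to the phenol, which also covers C–H bonds ortho to a single methoxy group. No ring is closed and no stereocentre is formed. The step needs site selectivity among five sp2 C–H bonds: C3–H sits between the C2 aryl group and the C4 carbonyl, C5–H between C4a and the C6 methoxy group, C2'–H between C1' and the 3'-methoxy group, and C6'–H is ortho to the bulky ring C, so only C5'–H, whose single ortho neighbour is the small 4'-methoxy group, is open to the crowded catalyst. Once C5' is borylated every remaining sp2 C–H is flanked on both sides, which should stop the reaction at monoborylation, and the isopropyl ether adds no aromatic C–H. The oxidation is run cold and briefly so that hydroperoxide attacks boron and not the pyranone.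

Step 7
Reactants: 10 2-(3-hydroxy-4,5-dimethoxyphenyl)-8-isopropoxy-6,7-dimethoxychromen-4-one
Product: 11 8-hydroxy-2-(3-hydroxy-4,5-dimethoxyphenyl)-6,7-dimethoxychromen-4-one
Conditions: BCl3 (1 M in CH2Cl2, 4 equiv), CH2Cl2, −78 to 0 °C; MeOH then water quench
Reagents that add atoms: none
Why: Lewis-acid dealkylation; BCl3 cleaves a secondary alkyl aryl ether at temperatures where methyl aryl ethers survive unless they are ortho to a carbonyl, and here C5 carries hydrogen, so no methoxy group is chelation-activated by the C4 carbonyl.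

**Compound list**
1 | 1-(2,3-dihydroxy-4-methoxyphenyl)ethan-1-one | CC(=O)c1ccc(OC)c(O)c1O | starting material
2 | 1-(2-hydroxy-3-isopropoxy-4-methoxyphenyl)ethan-1-one | CC(=O)c1ccc(OC)c(OC(C)C)c1O | intermediate
3 | 1-(5-bromo-2-hydroxy-3-isopropoxy-4-methoxyphenyl)ethan-1-one | CC(=O)c1cc(Br)c(OC)c(OC(C)C)c1O | intermediate
4 | 1-(2-hydroxy-3-isopropoxy-4,5-dimethoxyphenyl)ethan-1-one | CC(=O)c1cc(OC)c(OC)c(OC(C)C)c1O | intermediate
5 | 3,4-dimethoxybenzaldehyde | COc1ccc(C=O)cc1OC | starting material
6 | (E)-3-(3,4-dimethoxyphenyl)-1-(2-hydroxy-3-isopropoxy-4,5-dimethoxyphenyl)prop-2-en-1-one | COc1ccc(/C=C/C(=O)c2cc(OC)c(OC)c(OC(C)C)c2O)cc1OC | intermediate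
7 | racemic 2-(3,4-dimethoxyphenyl)-8-isopropoxy-6,7-dimethoxychroman-4-one (not isolated) | COc1ccc(C2CC(=O)c3cc(OC)c(OC)c(OC(C)C)c3O2)cc1OC | intermediate
8 | 2-(3,4-dimethoxyphenyl)-8-isopropoxy-6,7-dimethoxychromen-4-one | COc1ccc(-c2cc(=O)c3cc(OC)c(OC)c(OC(C)C)c3o2)cc1OC | intermediate
9 | 2-[3,4-dimethoxy-5-(4,4,5,5-tetramethyl-1,3,2-dioxaborolan-2-yl)phenyl]-8-isopropoxy-6,7-dimethoxychromen-4-one (not isolated) | COc1cc(-c2cc(=O)c3cc(OC)c(OC)c(OC(C)C)c3o2)cc(B2OC(C)(C)C(C)(C)O2)c1OC | intermediate
10 | 2-(3-hydroxy-4,5-dimethoxyphenyl)-8-isopropoxy-6,7-dimethoxychromen-4-one | COc1cc(-c2cc(=O)c3cc(OC)c(OC)c(OC(C)C)c3o2)cc(O)c1OC | intermediate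
11 | 8-hydroxy-2-(3-hydroxy-4,5-dimethoxyphenyl)-6,7-dimethoxychromen-4-one | COc1cc(-c2cc(=O)c3cc(OC)c(OC)c(O)c3o2)cc(O)c1OC | target

**Step count**
Total steps: 7. Longest linear sequence: 7 steps (1 to 11); aldehyde 5 enters in step 4.

**Steps most likely to fail**

1. Step 6. The in-plane methyl of the 4'-methoxy group may shield C5'–H so that C–H activation is slow or drifts to C6'. Pinacolborane may also reduce the pyranone, or hydroperoxide may attack ring C during the oxidation. The fallback brings the ring B oxygen in with the aldehyde and sets out from compound 4. Purchased 3-hydroxy-4,5-dimethoxybenzaldehyde is alkylated (2-bromopropane, K2CO3, DMF, 50 °C) to 3-isopropoxy-4,5-dimethoxybenzaldehyde F1. Claisen–Schmidt condensation of F1 and 4 (KOH, EtOH, rt) should give (E)-1-(2-hydroxy-3-isopropoxy-4,5-dimethoxyphenyl)-3-(3-isopropoxy-4,5-dimethoxyphenyl)prop-2-en-1-one F2. Treatment with I2 (10 mol%) in DMSO at 120 °C should pass through racemic 8-isopropoxy-2-(3-isopropoxy-4,5-dimethoxyphenyl)-6,7-dimethoxychroman-4-one F3 to 8-isopropoxy-2-(3-isopropoxy-4,5-dimethoxyphenyl)-6,7-dimethoxychromen-4-one F4. BCl3 (CH2Cl2, −78 to 0 °C) then removes both isopropyl groups, and the fallback comes back to the route at compound 11.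

2. Step 3. Bromide exchange at the electron-rich ring, whose phenoxide is para to bromine, may be sluggish, with hydrodebromination back to 2 or aldol self-condensation of the ketone in hot methoxide. The fallback is an Elbs persulfate oxidation and sets out from compound 2. K2S2O8 in aqueous NaOH at rt should attack the position para to the phenoxide and give potassium 5-acetyl-4-hydroxy-3-isopropoxy-2-methoxyphenyl sulfate F5. Hot dilute HCl hydrolyses it to 1-(2,5-dihydroxy-3-isopropoxy-4-methoxyphenyl)ethan-1-one F6. MeI (1.05 equiv) with K2CO3 in acetone should methylate only the non-chelated 5-hydroxyl, and the fallback comes back to the route at compound 4.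

3. Step 1. Alkylation may occur at the wrong hydroxyl or twice, or the secondary bromide may react slowly at the flanked 3-hydroxyl and be lost by elimination. The fallback alkylates both hydroxyls and then removes one, and sets out from compound 1. Excess 2-bromopropane with Cs2CO3 in DMF at 80 °C should give 1-(2,3-diisopropoxy-4-methoxyphenyl)ethan-1-one F7. BCl3 (1.0 equiv, CH2Cl2, −78 °C) is held in a chelate by the acetyl carbonyl and the 2-oxygen and should cleave only the ortho ether, and the fallback comes back to the route at compound 2.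

**Further compounds**
F1 | step 6 | 3-isopropoxy-4,5-dimethoxybenzaldehyde | COc1cc(C=O)cc(OC(C)C)c1OC
F2 | step 6 | (E)-1-(2-hydroxy-3-isopropoxy-4,5-dimethoxyphenyl)-3-(3-isopropoxy-4,5-dimethoxyphenyl)prop-2-en-1-one | COc1cc(/C=C/C(=O)c2cc(OC)c(OC)c(OC(C)C)c2O)cc(OC(C)C)c1OC
F3 | step 6 | racemic 8-isopropoxy-2-(3-isopropoxy-4,5-dimethoxyphenyl)-6,7-dimethoxychroman-4-one | COc1cc(C2CC(=O)c3cc(OC)c(OC)c(OC(C)C)c3O2)cc(OC(C)C)c1OC
F4 | step 6 | 8-isopropoxy-2-(3-isopropoxy-4,5-dimethoxyphenyl)-6,7-dimethoxychromen-4-one | COc1cc(-c2cc(=O)c3cc(OC)c(OC)c(OC(C)C)c3o2)cc(OC(C)C)c1OC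
F5 | step 3 | potassium 5-acetyl-4-hydroxy-3-isopropoxy-2-methoxyphenyl sulfate | CC(=O)c1cc(OS(=O)(=O)[O-])c(OC)c(OC(C)C)c1O.[K+]
F6 | step 3 | 1-(2,5-dihydroxy-3-isopropoxy-4-methoxyphenyl)ethan-1-one | CC(=O)c1cc(O)c(OC)c(OC(C)C)c1O
F7 | step 1 | 1-(2,3-diisopropoxy-4-methoxyphenyl)ethan-1-one | CC(=O)c1ccc(OC)c(OC(C)C)c1OC(C)C
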